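Ring C is built from a cut at C2–C3, with O1 starting on C3 instead of C2. A 2-lithiated 4,6-disiloxybenzofuran (ring A with O1, C3 and C4) adds to the ring B aldehyde. Asymmetric hydrogenation then gives a 2-(α-hydroxybenzyl)-2,3-dihydrobenzofuran. In the key step the benzylic carbinol carbon (future C2) ionises, O1 moves from C3 to C2 through a bridged oxonium ion, and water enters at C3. The five-membered ring O1–C3–C4–C4a–C8a becomes the pyran ring C, and the C3 centre dictates C2. The step exploits the ether oxygen O1 vicinal to the ring B benzylic carbon. Oxidation, hydride delivery anti to ring B, feruloylation and desilylation follow.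

Key step: step 7

Remark: TBS = tert-butyldimethylsilyl. Flavan numbering (O1, C2, C3, C4, C4a, C8a; rings A, B, C) is used whenever atoms of the target are meant.

Step 1
Reactants: 1 4,6-dihydroxy-1-benzofuran-3(2H)-one
Product: 2 4,6-bis(TBSO)-1-benzofuran-3(2H)-one
Conditions: TBSCl (2.3 equiv), imidazole, DMF, 0 °C to rt
Reagents that add atoms: tert-butyldimethylsilyl chloride, CC(C)(C)[Si](C)(C)Cl
Why: Imidazole-mediated O-silylation of both phenols, with silyl ethers used on every phenol of the route because fluoride removes them at the end without touching the cinnamate C=C or the C3 ester, which hydrogenolysis of benzyl ethers would not allow.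

Step 2
Reactants: 2 4,6-bis(TBSO)-1-benzofuran-3(2H)-one
Product: 4 4,6-bis(TBSO)-1-benzofuran, via 2,3-dihydrobenzofuran-3-ol 3 (not isolated)
Conditions: NaBH4, THF–MeOH, 0 °C; then 1 M HCl, rt
Reagents that add atoms: none
Why: Borohydride reduction of the ketone followed by acid-induced dehydration of the electron-rich benzylic alcohol 3, driven by aromatisation to the benzofuran.

Step 3
Reactants: 5 methyl 3,5-dihydroxy-4-methoxybenzoate
Product: 6 methyl 3,5-bis(TBSO)-4-methoxybenzoate
Conditions: TBSCl (2.3 equiv), imidazole, DMF, rt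
Reagents that add atoms: tert-butyldimethylsilyl chloride, CC(C)(C)[Si](C)(C)Cl
Why: The same imidazole-mediated O-silylation masks the two ring B phenols that flank the 4-methoxy group.

Step 4
Reactants: 6 methyl 3,5-bis(TBSO)-4-methoxybenzoate
Product: 7 3,5-bis(TBSO)-4-methoxybenzaldehyde
Conditions: i-Bu2AlH (1.05 equiv), CH2Cl2, −78 °C; MeOH at −78 °C, then aq. potassium sodium tartrate
Reagents that add atoms: none
Why: Partial reduction of an ester with one equivalent of i-Bu2AlH at low temperature, where quenching in the cold should stop the reduction at the aldehyde level.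

Step 5
Reactants: 4 4,6-bis(TBSO)-1-benzofuran; 7 3,5-bis(TBSO)-4-methoxybenzaldehyde
Product: 9 rac-[4,6-bis(TBSO)-1-benzofuran-2-yl][3,5-bis(TBSO)-4-methoxyphenyl]methanol, via 2-lithiobenzofuran 8 (not isolated)
Conditions: n-BuLi (1.05 equiv), THF, −78 °C; then 7, −78 °C; sat. aq. NH4Cl
Reagents that add atoms: none
Why: Benzofurans are deprotonated selectively at C2 by n-BuLi, and 1,2-addition of 8 to aldehyde 7 forges the future C2–C3 bond, giving a racemic carbinol whose configuration does not matter because step 7 erases it.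

Step 6
Reactants: 9 rac-[4,6-bis(TBSO)-1-benzofuran-2-yl][3,5-bis(TBSO)-4-methoxyphenyl]methanol
Product: 10 [(2R)-4,6-bis(TBSO)-2,3-dihydro-1-benzofuran-2-yl][3,5-bis(TBSO)-4-methoxyphenyl]methanol (both carbinol epimers)
Conditions: [Ru(cod)(2-methylallyl)2] (5 mol %), 1,3-bis[1-(naphthalen-1-yl)ethyl]imidazolinium tetrafluoroborate (10 mol %, the antipode that gives 2R), KOt-Bu (15 mol %), toluene–hexane; H2 (60 bar), 25 °C
Reagents that add atoms: none
Why: Asymmetric hydrogenation of a 2-substituted benzofuran with a chiral ruthenium bis(N-heterocyclic carbene) catalyst saturates only the furan C=C bond, and catalyst control of the face that takes up hydrogen sets the ring carbon (future C3) as R.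

Step 7
Reactants: 10 [(2R)-4,6-bis(TBSO)-2,3-dihydro-1-benzofuran-2-yl][3,5-bis(TBSO)-4-methoxyphenyl]methanol (both carbinol epimers)
Product: 12 (2R,3S)-5,7-bis(TBSO)-2-[3,5-bis(TBSO)-4-methoxyphenyl]chroman-3-ol, via bridged oxonium ion 11 (not isolated)
Conditions: TsOH·H2O (10 mol %), H2O (5 equiv), (CF3)2CHOH–CH2Cl2 (4:1), 0.01 M, 0 °C to rt; the minor 2,3-cis diastereomer is removed by chromatography
Reagents that add atoms: water, O
Why: Protonation and loss of water at the benzylic carbinol carbon of either epimer of 10 gives a cation that the twisted, weakly donating 4-methoxy group of ring B stabilises only moderately, so the neighbouring ether oxygen O1 bridges it (3-exo-tet) to the 1-oxoniabicyclo[3.1.0]hexane-type ion 11, and water opens 11 by anti attack at the non-benzylic carbon C3 with cleavage of the O1–C3 fusion bond, which turns the five-membered ring into the pyran. The closest known reaction types are the rearrangement–ring expansion of 2-(1-sulfonyloxyalkyl)tetrahydrofurans to 3-acyloxytetrahydropyrans with Zn(OAc)2 and the acid-induced change of 2-(1-hydroxy-1-methylethyl)-2,3-dihydrobenzofurans into 2,2-dimethylchroman-3-ols. C3 is inverted (R in 10, S in 12) by the SN2-type opening, and C2 is set as R because ring B takes the exo position of 11, trans to C4, so both carbinol epimers should converge on the 2,3-trans product. The selectivity needed is attack at C3 rather than at the benzylic carbon: benzylic capture only regenerates 10 and is reversible under acid, whereas the C3 alcohol cannot re-ionise and the six-membered ring is less strained, so the equilibrium should drain to 12. Loss of the C3 proton (towards a 2-benzylbenzofuran) and intermolecular Friedel–Crafts attack by ring A are held back by the non-basic fluoroalcohol, the bulky silyl ethers and high dilution.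

Step 8
Reactants: 12 (2R,3S)-5,7-bis(TBSO)-2-[3,5-bis(TBSO)-4-methoxyphenyl]chroman-3-ol
Product: 13 (2R)-5,7-bis(TBSO)-2-[3,5-bis(TBSO)-4-methoxyphenyl]chroman-3-one
Conditions: Dess–Martin periodinane (1.3 equiv), CH2Cl2, 0 °C to rt; used without delay
Reagents that add atoms: none
Why: Dess–Martin oxidation under essentially neutral conditions removes the C3 centre, which has done its relay work, without enolising the labile C2 centre, as is established for protected 2,3-trans flavan-3-ols.

Step 9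
Reactants: 13 (2R)-5,7-bis(TBSO)-2-[3,5-bis(TBSO)-4-methoxyphenyl]chroman-3-one
Product: 14 (2R,3R)-5,7-bis(TBSO)-2-[3,5-bis(TBSO)-4-methoxyphenyl]chroman-3-ol
Conditions: LiBH(s-Bu)3 (1.3 equiv), THF, −78 °C; sat. aq. NH4Cl
Reagents that add atoms: none
Why: Substrate-controlled ketone reduction with a bulky trialkylborohydride, in which hydride reaches the C3 carbonyl from the face opposite ring B at C2 and so gives the axial alcohol with the 2,3-cis (2R,3R) relationship.

Step 10
Reactants: 15 (E)-ferulic acid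
Product: 17 (E)-3-[4-(TBSO)-3-methoxyphenyl]prop-2-enoic acid, via bis-silylated silyl ester 16 (not isolated)
Conditions: TBSCl (2.4 equiv), imidazole, DMF, rt; then AcOH–THF–H2O, rt
Reagents that add atoms: tert-butyldimethylsilyl chloride, CC(C)(C)[Si](C)(C)Cl
Why: Exhaustive O-silylation followed by selective hydrolysis of the far more labile silyl ester leaves the aryl silyl ether and frees the acid.

Step 11
Reactants: 14 (2R,3R)-5,7-bis(TBSO)-2-[3,5-bis(TBSO)-4-methoxyphenyl]chroman-3-ol; 17 (E)-3-[4-(TBSO)-3-methoxyphenyl]prop-2-enoic acid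
Product: 18 (2R,3R)-5,7-bis(TBSO)-2-[3,5-bis(TBSO)-4-methoxyphenyl]chroman-3-yl (E)-3-[4-(TBSO)-3-methoxyphenyl]prop-2-enoate
Conditions: DCC (1.5 equiv), DMAP (0.3 equiv), CH2Cl2, 0 °C to rt
Reagents that add atoms: none
Why: Steglich esterification acylates the only free hydroxyl group at oxygen, so neither C3 nor C2 nor the E alkene is touched.

Step 12
Reactants: 18 penta-TBS ether of the target
Product: 19 4'-O-methylepigallocatechin-3-O-ferulate
Conditions: HF·pyridine, pyridine–THF, 0 °C to rt, argon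
Reagents that add atoms: none
Why: Fluoride-driven cleavage of the five aryl silyl ethers under buffered, weakly acidic conditions should leave the ester, the cinnamate C=C, both methyl ethers and the base-sensitive C2 centre intact.

Compound list
1 | 4,6-dihydroxy-1-benzofuran-3(2H)-one | O=C1COc2cc(O)cc(O)c12 | starting material
2 | 4,6-bis(TBSO)-1-benzofuran-3(2H)-one | O=C1COc2cc(O[Si](C)(C)C(C)(C)C)cc(O[Si](C)(C)C(C)(C)C)c12 | intermediate
3 | rac-4,6-bis(TBSO)-2,3-dihydro-1-benzofuran-3-ol | OC1COc2cc(O[Si](C)(C)C(C)(C)C)cc(O[Si](C)(C)C(C)(C)C)c12 | intermediate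
4 | 4,6-bis(TBSO)-1-benzofuran | CC(C)(C)[Si](C)(C)Oc1cc(O[Si](C)(C)C(C)(C)C)c2ccoc2c1 | intermediate
5 | methyl 3,5-dihydroxy-4-methoxybenzoate | COC(=O)c1cc(O)c(OC)c(O)c1 | starting material
6 | methyl 3,5-bis(TBSO)-4-methoxybenzoate | COC(=O)c1cc(O[Si](C)(C)C(C)(C)C)c(OC)c(O[Si](C)(C)C(C)(C)C)c1 | intermediate
7 | 3,5-bis(TBSO)-4-methoxybenzaldehyde | O=Cc1cc(O[Si](C)(C)C(C)(C)C)c(OC)c(O[Si](C)(C)C(C)(C)C)c1 | intermediate
8 | 2-lithio-4,6-bis(TBSO)-1-benzofuran | [Li]c1cc2c(O[Si](C)(C)C(C)(C)C)cc(O[Si](C)(C)C(C)(C)C)cc2o1 | intermediate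
9 | rac-[4,6-bis(TBSO)-1-benzofuran-2-yl][3,5-bis(TBSO)-4-methoxyphenyl]methanol | OC(c1cc2c(O[Si](C)(C)C(C)(C)C)cc(O[Si](C)(C)C(C)(C)C)cc2o1)c1cc(O[Si](C)(C)C(C)(C)C)c(OC)c(O[Si](C)(C)C(C)(C)C)c1 | intermediate
10 | [(2R)-4,6-bis(TBSO)-2,3-dihydro-1-benzofuran-2-yl][3,5-bis(TBSO)-4-methoxyphenyl]methanol, both carbinol epimers | OC(c1cc(O[Si](C)(C)C(C)(C)C)c(OC)c(O[Si](C)(C)C(C)(C)C)c1)[C@H]1Cc2c(O[Si](C)(C)C(C)(C)C)cc(O[Si](C)(C)C(C)(C)C)cc2O1 | intermediate
11 | bridged oxonium ion: O1 bonded to C8a, C2 and C3, ring B exo (trans to C4) on the three-membered ring | COc1c(O[Si](C)(C)C(C)(C)C)cc(cc1O[Si](C)(C)C(C)(C)C)[C@@H]1[C@H]2Cc3c(O[Si](C)(C)C(C)(C)C)cc(O[Si](C)(C)C(C)(C)C)cc3[O+]12 | intermediate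
12 | (2R,3S)-5,7-bis(TBSO)-2-[3,5-bis(TBSO)-4-methoxyphenyl]chroman-3-ol | O[C@H]1Cc2c(O[Si](C)(C)C(C)(C)C)cc(O[Si](C)(C)C(C)(C)C)cc2O[C@@H]1c1cc(O[Si](C)(C)C(C)(C)C)c(OC)c(O[Si](C)(C)C(C)(C)C)c1 | intermediate
13 | (2R)-5,7-bis(TBSO)-2-[3,5-bis(TBSO)-4-methoxyphenyl]chroman-3-one | O=C1Cc2c(O[Si](C)(C)C(C)(C)C)cc(O[Si](C)(C)C(C)(C)C)cc2O[C@@H]1c1cc(O[Si](C)(C)C(C)(C)C)c(OC)c(O[Si](C)(C)C(C)(C)C)c1 | intermediate
14 | (2R,3R)-5,7-bis(TBSO)-2-[3,5-bis(TBSO)-4-methoxyphenyl]chroman-3-ol | O[C@@H]1Cc2c(O[Si](C)(C)C(C)(C)C)cc(O[Si](C)(C)C(C)(C)C)cc2O[C@@H]1c1cc(O[Si](C)(C)C(C)(C)C)c(OC)c(O[Si](C)(C)C(C)(C)C)c1 | intermediate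
15 | (E)-ferulic acid | COc1cc(/C=C/C(=O)O)ccc1O | starting material
16 | TBS (E)-3-[4-(TBSO)-3-methoxyphenyl]prop-2-enoate | COc1cc(/C=C/C(=O)O[Si](C)(C)C(C)(C)C)ccc1O[Si](C)(C)C(C)(C)C | intermediate
17 | (E)-3-[4-(TBSO)-3-methoxyphenyl]prop-2-enoic acid | COc1cc(/C=C/C(=O)O)ccc1O[Si](C)(C)C(C)(C)C | intermediate
18 | (2R,3R)-5,7-bis(TBSO)-2-[3,5-bis(TBSO)-4-methoxyphenyl]chroman-3-yl (E)-3-[4-(TBSO)-3-methoxyphenyl]prop-2-enoate | COc1cc(/C=C/C(=O)O[C@@H]2Cc3c(O[Si](C)(C)C(C)(C)C)cc(O[Si](C)(C)C(C)(C)C)cc3O[C@@H]2c2cc(O[Si](C)(C)C(C)(C)C)c(OC)c(O[Si](C)(C)C(C)(C)C)c2)ccc1O[Si](C)(C)C(C)(C)C | intermediate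
19 | 4'-O-methylepigallocatechin-3-O-ferulate | COc1cc(/C=C/C(=O)O[C@@H]2Cc3c(O)cc(O)cc3O[C@@H]2c2cc(O)c(OC)c(O)c2)ccc1O | target

Total step count: 12. Longest linear sequence: 9 steps (1, 2, 5, 6, 7, 8, 9, 11, 12; the branch 3, 4, 5, 6, 7, 8, 9, 11, 12 is equally long).

Steps most likely to fail

1. Step 7.
   - **Risk:** The benzylic cation may lose the C3 proton, or suffer a 1,2-hydride shift, and aromatise to a benzofuran faster than O1 bridges it. Capture may stop at the benzylic carbon. Reversible ionisation of the new C2–O1 bond may erode the trans selectivity and hence the relay of configuration.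
   - **Fallback:** This replaces the reversible acid equilibration of the free alcohol by an irreversible solvolysis of a discrete sulfonate with external acetate. It sets out from 10. ClCH2SO2Cl and 2,6-lutidine in CH2Cl2 at −40 °C convert 10 into the benzylic chloromethanesulfonate F1, which is used crude. Zn(OAc)2 in aqueous AcOH–dioxane should induce the same O1 shift and deliver the ring-expanded (2R,3S)-chroman-3-yl acetate F2. Reductive removal of the acetyl group with i-Bu2AlH at −78 °C, which spares the aryl silyl ethers, comes back to the route at 12.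

2. Step 6.
   - **Risk:** The bulky, oxygenated 2-substituent may slow turnover. In one enantiomer of racemic 9 the carbinol centre may oppose the catalyst, which would mean poor facial selectivity at the ring carbon.
   - **Fallback:** This sets the centre by dynamic kinetic resolution instead of by arene hydrogenation, and it sets out from 9. MnO2 in CH2Cl2 gives the 2-aroylbenzofuran F3. H2 over palladium on carbon in EtOAc saturates the conjugated furan C=C bond to the racemic, configurationally labile 2-aroyl-2,3-dihydrobenzofuran F4. Transfer hydrogenation with RuCl(p-cymene)(TsDPEN) (the antipode that gives 2R) in HCO2H–Et3N with added DBU should reduce the faster-reacting enantiomer while the α-aryloxy ketone racemises. The route is rejoined at 10, now as one carbinol epimer.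

3. Step 4.
   - **Risk:** Over-reduction of the aromatic ester to the benzyl alcohol may compete with clean arrest at the aldehyde.
   - **Fallback:** This accepts full reduction and re-oxidises, and it sets out from 6. Excess i-Bu2AlH at 0 °C gives 3,5-bis(TBSO)-4-methoxybenzyl alcohol F5. MnO2 in CH2Cl2 oxidises this benzylic alcohol and comes back to the route at 7.

Further compounds
F1 | step 7 | [(2R)-4,6-bis(TBSO)-2,3-dihydro-1-benzofuran-2-yl][3,5-bis(TBSO)-4-methoxyphenyl]methyl chloromethanesulfonate | ClCS(=O)(=O)OC(c1cc(O[Si](C)(C)C(C)(C)C)c(OC)c(O[Si](C)(C)C(C)(C)C)c1)[C@H]1Cc2c(O[Si](C)(C)C(C)(C)C)cc(O[Si](C)(C)C(C)(C)C)cc2O1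
F2 | step 7 | (2R,3S)-5,7-bis(TBSO)-2-[3,5-bis(TBSO)-4-methoxyphenyl]chroman-3-yl acetate | CC(=O)O[C@H]1Cc2c(O[Si](C)(C)C(C)(C)C)cc(O[Si](C)(C)C(C)(C)C)cc2O[C@@H]1c1cc(O[Si](C)(C)C(C)(C)C)c(OC)c(O[Si](C)(C)C(C)(C)C)c1
F3 | step 6 | [4,6-bis(TBSO)-1-benzofuran-2-yl][3,5-bis(TBSO)-4-methoxyphenyl]methanone | O=C(c1cc2c(O[Si](C)(C)C(C)(C)C)cc(O[Si](C)(C)C(C)(C)C)cc2o1)c1cc(O[Si](C)(C)C(C)(C)C)c(OC)c(O[Si](C)(C)C(C)(C)C)c1
F4 | step 6 | rac-[4,6-bis(TBSO)-2,3-dihydro-1-benzofuran-2-yl][3,5-bis(TBSO)-4-methoxyphenyl]methanone | O=C(c1cc(O[Si](C)(C)C(C)(C)C)c(OC)c(O[Si](C)(C)C(C)(C)C)c1)C1Cc2c(O[Si](C)(C)C(C)(C)C)cc(O[Si](C)(C)C(C)(C)C)cc2O1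
F5 | step 4 | [3,5-bis(TBSO)-4-methoxyphenyl]methanol | OCc1cc(O[Si](C)(C)C(C)(C)C)c(OC)c(O[Si](C)(C)C(C)(C)C)c1
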